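# Synthesis plan for selaginellin F by aryne insertion into a symmetric 1,3-diketone

## The problem

Selaginellin F has no stereocentre; the difficulty is ring A, a benzene carrying four different carbon substituents on four neighbouring positions. These are the hydroxymethyl group at C5, the arylethynyl group at C6, the quinone methide carbon C7 at C1 and the resorcinol ring B at C2; only C3 and C4 bear hydrogen. C1 is flanked on both sides, so every bond made to C1 or C7 is made at a crowded centre, and the order of introduction of the C1, C2 and C6 groups decides whether the late steps are feasible. With no stereochemistry to relay, the control problem is regiochemistry on ring A.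

The sensitive functions are the quinone methide (an electrophile at C7, best formed last), the electron-rich diaryl alkyne (no hydrogenation, limited acid), the free resorcinol and the benzylic alcohol next to the alkyne. This limits protecting groups to those removed by mild acid or by zerovalent palladium.

The enabling feature is that C1 and C6 carry a one-carbon arm (C7) and a two-carbon arm (C8–C9) that both end in a 4-hydroxyphenyl ring. At the ketone oxidation level, C7(=O)Ar and C8H2–C9(=O)Ar are the two halves of a symmetric 1,3-diaryl-1,3-diketone into whose C7–C8 bond the C1–C6 edge of ring A has been inserted. Since the two aryl groups on C7 are identical and the quinone methide is the dehydrated form of a bis(4-hydroxyphenyl)carbinol, one aryl can arrive with the diketone and the other from an aryl nucleophile at the end.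

## Retrosynthesis

**31 ⇒ 30.** The exocyclic C7=C bond of target 31 is traced back to the C7–OH bond of triaryl carbinol 30, in which all six hydroxyls are methoxymethyl (MOM) acetals. One acid treatment should free the phenols and ionise the carbinol, so the electrophilic quinone methide appears only in the last flask. Oxidising a triarylmethane would expose a free resorcinol to an oxidant, and methyl ethers would need a boron trihalide next to the alkyne. The forward step must clear an aliphatic acetal without adding water or the neighbouring hydroxymethyl group across the alkyne.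

**30 ⇒ 26 + 29.** The C7–aryl bond is cut to diaryl ketone 26 and aryllithium 29 (from bromide 28, from 4-bromophenol 27). Because the two C7 aryls are the same, it does not matter which is added last, and a ketone at C7 is exactly what the key step delivers. Only one addition to a hindered but non-enolisable ketone is asked.

**26 ⇒ 21 + 25.** The biaryl bond C2–C1' is cut to aryl triflate 21 and boronic acid 25 (from bromide 23, from 4-bromoresorcinol 22). Ring B is bought with both oxygens in place. Carrying ring B through the aryne step would replace the C2 oxygen by an aryl group with no electronic bias on the aryne. The C2 oxygen therefore serves twice, first as regiochemical director and then as leaving group. The forward step is a coupling ortho to an aroyl group with an ortho-alkoxy boronic acid.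

**21 ⇒ 20 ⇒ 19.** Functional-group changes only: triflate 21 from phenol 20, and 20 from allyl ether 19. Allyl is orthogonal to MOM and is removed by zerovalent palladium without touching the alkyne.

**19 ⇒ 17.** The two π bonds of C8≡C9 are traced back to aryl benzyl ketone 17 through enol triflate 18; the C9 oxygen is a latent leaving group and C8 is the only enolisable position. A Sonogashira route would need a C6 halide between two substituents and a separate construction of the C1 ketone, that is, two independent couplings at crowded positions.

**17 ⇒ 9 + 14 (key disconnection).** C6–C8 and C1–C7 are cut together. Ketone 17 is diketone 14 with the C1–C6 bond of aryne 15 inserted into its central C–C bond, by way of benzocyclobutenoxide 16; the aryne comes from silyl triflate 9. One step installs both arms, each already carrying its aryl group and its correct chain length. The symmetry of 14 removes any question of which carbonyl is attacked. The forward reaction must bond the enolate carbon to C6 and not C1, which is the task of the C2 allyloxy group. Ring A is simplified from four contiguous substituents to a precursor with two.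

**14 ⇒ 11 + 13.** The diketone is cut at a carbonyl–CH2 bond by a crossed Claisen condensation of ketone 11 and ester 13, the MOM ethers of 4'-hydroxyacetophenone 10 and methyl 4-hydroxybenzoate 12.

**9 ⇒ 8 ⇒ 4 ⇒ 3 ⇒ 2 ⇒ 1.** MOM ether 9 comes from alcohol 8. The C1–Si bond and the C6–O triflate of 8 come from an ortho-bromophenol by O-silylation, bromine–lithium exchange, O-to-C silyl shift and triflation (via 5, 6 and 7). The bromine of 2-bromoresorcinol 1 marks C1 and its two oxygens become the C2 and C6 oxygens. The missing C5 carbon is added by formylation at the only free position activated by both hydroxyls (2). The two hydroxyls are told apart by the hydrogen bond of one of them to the new aldehyde (3), and reduction gives diol 4. The benzylic hydroxyl of 4 is masked as a trimethylsilyl ether in the same silylation that prepares the phenol for the silyl shift, so phenol and benzylic alcohol never have to be distinguished in a protection step.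

## Roads not taken

**Alternative 1: anodic C–H lactonisation to set the ring B 2'-oxygen.** The cut is the C2'–O bond of ring B, traced to a C–H bond, with C7 held as the carbonyl of a six-membered aryl lactone. In the forward direction, constant-current electrolysis of biaryl acid A2 at a graphite anode gives an aroyloxy radical that attacks the pendent ring and, after further oxidation and proton loss, closes lactone A1.

- Merits: the lactone would accept two equivalents of an aryllithium such as 29 and deliver both C7 aryl groups and the free 2'-hydroxyl in one operation. This uses the C7 symmetry more fully than the chosen plan, which needs a separate aryl addition. No chemical oxidant is needed, and the bromine at C6 is a ready Sonogashira handle.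
- Weak points: the 2'-oxygen can simply be bought with ring B, so the key step solves a problem the target does not pose. Acid A2 is itself a ring A with four contiguous substituents, whose preparation is the real difficulty and is left open. The pivalates would consume aryllithium. The Sonogashira coupling must occur at a bromide flanked by the lactone carbonyl and the acyloxymethyl group. Radical attack on a 4'-oxygenated ring can also go through the ipso position with a 1,2-shift.
- Comparison: the chosen plan spends one more step on C7 but builds the C1 and C6 arms of ring A in a single step from a simple arene. This alternative leaves that problem untouched.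

**Alternative 2: triyne [2+2+2] cyclotrimerisation to a ring A bis-lactone.** The cut removes three bonds of ring A (C1–C2, C3–C4, C5–C6). Triyne A4 is a mixed aryl/propargyl diester of an acetylenedicarboxylate. With RhCl(PPh3)3 (univalent rhodium) under high dilution it would close ring A, the aryl lactone and the phthalide at once to give A3.

- Merits: ring A regiochemistry is fixed by the tethers and does not rest on aryne polarisation, which is a real advantage over the chosen plan. The step is an isomerisation with full atom economy, and the tether also places the 2'-oxygen.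
- Weak points: A4 is an aryl ynoate, a strong Michael acceptor and acylating agent that is hard to make unsymmetrically and to store. Both tethers are esters that prefer extended conformations, so oligomerisation competes. In A3 the C6 substituent arrives as a lactone carboxyl that must be reduced, homologated by one carbon and then arylated. The two lactones must be distinguished.
- Comparison: the overall length is probably similar. Against the better regiocontrol of A3, the chosen plan offers robust building blocks and arms that arrive at full length with their aryl groups attached.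

**Alternative 3: ketodiester plus cinnamaldehyde [3+3], late aromatisation.** The cuts are C1–C2 and C4–C5. Ketodiester A7 would add through one α-carbon to the β-carbon of enal A6 and condense through the other α-carbon with the aldehyde, under an amine–acid catalyst, to give racemic cyclohexadienol diester A5.

- Merits: the materials are the cheapest of all the routes and the chemistry is classical. Every ring A carbon receives its substituent without regiochemical ambiguity, and in this respect the route is more predictable than an aryne. The C6 oxygen becomes a triflate for Sonogashira coupling, and the C1 ester can take both C7 aryl groups at once.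
- Weak points: A5 must be dehydrogenated, and its stereocentre is made only to be destroyed. The two methyl esters flank the C6 oxygen and differ only in their other neighbour, yet one must become CH2OH and the other a diaryl carbinol. The coupling occurs at a triflate between two esters, and A6 needs its own preparation.
- Comparison: the step count is likely comparable. The chosen plan avoids ester differentiation, aromatisation and redox adjustment of the arms. It concentrates its uncertainty in one step, whose bias has a clear physical origin.

Key step: step 9

## Route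

Remark on the chemistry: the target is treated as the open quinone methide drawn; the two 4-oxyphenyl rings on C7 interconvert by tautomerism, so no double-bond geometry has to be set. Locants C1–C9 and ring letters follow the numbering in "The problem".

Step 1
Reactants: 1 2-bromoresorcinol
Product: 2 3-bromo-2,4-dihydroxybenzaldehyde
Conditions: POCl3, DMF, MeCN, 0 °C to rt; then H2O, 50 °C
Reagents that add atoms: N,N-dimethylformamide (CN(C)C=O); water (O)
Why: Vilsmeier–Haack formylation; the chloroiminium ion attacks the only free position activated by both hydroxyls (ortho to one, para to the other, C2 being blocked by bromine), the iminium salt formed deactivates the ring against a second formylation, and hydrolysis gives the aldehyde.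

Step 2
Reactants: 2 3-bromo-2,4-dihydroxybenzaldehyde
Product: 3 4-(allyloxy)-3-bromo-2-hydroxybenzaldehyde
Conditions: allyl bromide (1.1 equiv), KHCO3, DMF, 40 °C
Reagents that add atoms: allyl bromide (C=CCBr)
Why: Williamson etherification; the 2-hydroxyl is held in a hydrogen bond to the formyl group and is flanked on both sides, so a weak base should alkylate only the more acidic, freer 4-hydroxyl para to the aldehyde.

Step 3
Reactants: 3 4-(allyloxy)-3-bromo-2-hydroxybenzaldehyde
Product: 4 3-(allyloxy)-2-bromo-6-(hydroxymethyl)phenol
Conditions: NaBH4, MeOH/THF, 0 °C; work-up near neutral pH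
Reagents that add atoms: none
Why: Borohydride reduction of an aryl aldehyde; the aryl bromide and allyl ether are inert, and a neutral work-up avoids ortho-quinone methide chemistry of the salicyl alcohol.

Step 4
Reactants: 4 3-(allyloxy)-2-bromo-6-(hydroxymethyl)phenol
Product: 8 3-(allyloxy)-6-(hydroxymethyl)-2-(trimethylsilyl)phenyl trifluoromethanesulfonate, via bis(trimethylsilyl) ether 5 (not isolated), via lithium 2-silylphenolate 6 (not isolated), via silyl ether triflate 7 (not isolated)
Conditions: (Me3Si)2NH, Me3SiCl (cat.), THF, 65 °C, then evaporate; n-BuLi (1.05 equiv), THF, −78 °C; Tf2O (1.1 equiv), −78 to 0 °C; citric acid, MeOH/H2O, 0 °C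
Reagents that add atoms: hexamethyldisilazane (C[Si](C)(C)N[Si](C)(C)C); trifluoromethanesulfonic anhydride (O=S(=O)(OS(=O)(=O)C(F)(F)F)C(F)(F)F)
Why: O-silylation of both hydroxyls, bromine–lithium exchange at −78 °C and 1,3 O-to-C silyl shift (retro-Brook rearrangement) driven by formation of the lithium phenolate, then O-triflation, is the standard route from ortho-bromophenols to ortho-silylaryl triflates. The benzylic trimethylsilyl ether only masks the alcohol during metalation and is lost in the mild acidic methanol treatment, while the aryl–silicon bond, now on a ring deactivated by the triflate, should stay.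

Step 5
Reactants: 8 3-(allyloxy)-6-(hydroxymethyl)-2-(trimethylsilyl)phenyl trifluoromethanesulfonate
Product: 9 3-(allyloxy)-6-[(methoxymethoxy)methyl]-2-(trimethylsilyl)phenyl trifluoromethanesulfonate
Conditions: MOMCl, iPr2NEt, CH2Cl2, 0 °C to rt
Reagents that add atoms: chloromethyl methyl ether (COCCl)
Why: Acetal (MOM ether) formation on a primary alcohol under amine base; no fluoride or strong nucleophile is present, so the silyl triflate should be untouched.

Step 6
Reactants: 10 4'-hydroxyacetophenone
Product: 11 1-[4-(methoxymethoxy)phenyl]ethan-1-one
Conditions: MOMCl, iPr2NEt, CH2Cl2, 0 °C to rt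
Reagents that add atoms: chloromethyl methyl ether (COCCl)
Why: Routine MOM protection of a phenol.

Step 7
Reactants: 12 methyl 4-hydroxybenzoate
Product: 13 methyl 4-(methoxymethoxy)benzoate
Conditions: MOMCl, iPr2NEt, CH2Cl2, 0 °C to rt
Reagents that add atoms: chloromethyl methyl ether (COCCl)
Why: Routine MOM protection of a phenol; the free phenoxide would otherwise deactivate the ester in the next step.

Step 8
Reactants: 11 1-[4-(methoxymethoxy)phenyl]ethan-1-one; 13 methyl 4-(methoxymethoxy)benzoate
Product: 14 1,3-bis[4-(methoxymethoxy)phenyl]propane-1,3-dione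
Conditions: NaH (2.5 equiv), THF, 0 to 65 °C; aq. NH4Cl
Reagents that add atoms: none
Why: Crossed Claisen condensation; only the ketone is enolisable and only the ester can act as acceptor, and deprotonation of the product diketone by the second equivalent of NaH drives the equilibrium.

Step 9
Reactants: 9 3-(allyloxy)-6-[(methoxymethoxy)methyl]-2-(trimethylsilyl)phenyl trifluoromethanesulfonate; 14 1,3-bis[4-(methoxymethoxy)phenyl]propane-1,3-dione
Product: 17 2-{3-(allyloxy)-2-[4-(methoxymethoxy)benzoyl]-6-[(methoxymethoxy)methyl]phenyl}-1-[4-(methoxymethoxy)phenyl]ethan-1-one, via aryne 15 (not isolated), via cesium benzocyclobutenoxide 16 (not isolated)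
Conditions: CsF (2.5 equiv), MeCN, 80 °C; 9 (1.25 equiv) to 14 (1.0 equiv)
Reagents that add atoms: none
Why: Fluoride attacks the trimethylsilyl group of 9 and the resulting aryl anion expels triflate, giving aryne 15. The cesium enolate of 14 adds through its central carbon to C6; the aryl anion formed at C1 closes onto the neighbouring carbonyl (4-exo-trig) to benzocyclobutenoxide 16, whose retro-aldol opening breaks the former C7–C8 bond, leaves the aroyl group on C1 and the enolate of the C6 benzyl ketone, and this enolate is protonated by fresh 14, which carries the chain. The closest known reaction type is the fluoride-induced acyl-alkylation of arynes by β-ketoesters and 1,3-diketones (formal insertion of the aryne into the C–C σ bond), which is established for 3-alkoxyarynes. The four-membered ring is transient and no ring is kept; the product has no stereocentre and the two stereocentres of 16 vanish on fragmentation. The selectivity required is bond formation at C6 and not at C1: the inductively withdrawing allyloxy group at C2 distorts the aryne so that C6 is the flatter, more electrophilic terminus, and attack there places the negative charge on C1 next to the C–O bond where it is best stabilised; the CH2OMOM group at C5 is the only factor (steric) working against it. Because 14 is symmetric, ring closure on either carbonyl gives the same product, and the soft, doubly stabilised enolate should react at carbon and not at oxygen. Product 17 is less acidic than 14, so while 14 is present its enolate is not formed to a competitive extent and a second arylation is held back.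

Step 10
Reactants: 17 2-{3-(allyloxy)-2-[4-(methoxymethoxy)benzoyl]-6-[(methoxymethoxy)methyl]phenyl}-1-[4-(methoxymethoxy)phenyl]ethan-1-one
Product: 19 [6-(allyloxy)-3-[(methoxymethoxy)methyl]-2-{[4-(methoxymethoxy)phenyl]ethynyl}phenyl][4-(methoxymethoxy)phenyl]methanone, via (Z)-enol triflate 18 (not isolated)
Conditions: KN(SiMe3)2 (1.1 equiv), THF, −78 °C; PhNTf2 (1.1 equiv), −78 to 0 °C; KN(SiMe3)2 (1.5 equiv), 0 °C to rt; aq. NH4Cl
Reagents that add atoms: none
Why: Enolate O-sulfonylation followed by base-induced elimination, the standard ketone-to-alkyne sequence; the conjugated potassium enolate (aryl cis to oxygen) gives the (Z)-enol triflate 18, whose vinylic hydrogen is anti to the triflate, so the second portion of hindered amide base should effect anti-E2 elimination. The C1 diaryl ketone has no α-hydrogen and does not add the silylamide.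

Step 11
Reactants: 19 [6-(allyloxy)-3-[(methoxymethoxy)methyl]-2-{[4-(methoxymethoxy)phenyl]ethynyl}phenyl][4-(methoxymethoxy)phenyl]methanone
Product: 20 [6-hydroxy-3-[(methoxymethoxy)methyl]-2-{[4-(methoxymethoxy)phenyl]ethynyl}phenyl][4-(methoxymethoxy)phenyl]methanone
Conditions: Pd(PPh3)4 (5 mol %), morpholine, THF, rt
Reagents that add atoms: none
Why: Tsuji–Trost-type deallylation; zerovalent palladium ionises the allyl aryl ether to a π-allyl complex and the phenoxide, and morpholine captures the allyl group; MOM ethers, alkyne and ketone are not affected.

Step 12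
Reactants: 20 [6-hydroxy-3-[(methoxymethoxy)methyl]-2-{[4-(methoxymethoxy)phenyl]ethynyl}phenyl][4-(methoxymethoxy)phenyl]methanone
Product: 21 2-[4-(methoxymethoxy)benzoyl]-4-[(methoxymethoxy)methyl]-3-{[4-(methoxymethoxy)phenyl]ethynyl}phenyl trifluoromethanesulfonate
Conditions: Tf2O, pyridine, CH2Cl2, 0 °C
Reagents that add atoms: trifluoromethanesulfonic anhydride (O=S(=O)(OS(=O)(=O)C(F)(F)F)C(F)(F)F)
Why: O-sulfonylation of a phenol; pyridine buffers the triflic acid so the acetals survive, and ortho-acylphenols are triflated routinely under these conditions.

Step 13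
Reactants: 22 4-bromoresorcinol
Product: 23 1-bromo-2,4-bis(methoxymethoxy)benzene
Conditions: MOMCl (2.5 equiv), iPr2NEt, CH2Cl2, 0 °C to rt
Reagents that add atoms: chloromethyl methyl ether (COCCl)
Why: Routine double MOM protection of a resorcinol.

Step 14
Reactants: 23 1-bromo-2,4-bis(methoxymethoxy)benzene
Product: 25 [2,4-bis(methoxymethoxy)phenyl]boronic acid, via aryllithium 24 (not isolated)
Conditions: n-BuLi, THF, −78 °C; B(OiPr)3, −78 °C to rt; aq. NH4Cl
Reagents that add atoms: triisopropyl borate (CC(C)OB(OC(C)C)OC(C)C); water (O)
Why: Bromine–lithium exchange (faster at −78 °C than ortho-lithiation between the acetals) and borylation of the aryllithium; near-neutral hydrolysis keeps the MOM groups.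

Step 15
Reactants: 21 2-[4-(methoxymethoxy)benzoyl]-4-[(methoxymethoxy)methyl]-3-{[4-(methoxymethoxy)phenyl]ethynyl}phenyl trifluoromethanesulfonate; 25 [2,4-bis(methoxymethoxy)phenyl]boronic acid
Product: 26 {2',4'-bis(methoxymethoxy)-4-[(methoxymethoxy)methyl]-3-{[4-(methoxymethoxy)phenyl]ethynyl}biphenyl-2-yl}[4-(methoxymethoxy)phenyl]methanone
Conditions: Pd(OAc)2 (5 mol %), SPhos (10 mol %), K3PO4, toluene/H2O, 80 °C
Reagents that add atoms: none
Why: Suzuki–Miyaura coupling; the triflate ortho to the carbonyl adds readily to zerovalent palladium formed in situ, and the bulky electron-rich biarylphosphine is the standard choice for ortho,ortho'-disubstituted biaryls and should be fast enough to outrun protodeboronation of the electron-rich boronic acid.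

Step 16
Reactants: 27 4-bromophenol
Product: 28 1-bromo-4-(methoxymethoxy)benzene
Conditions: MOMCl, iPr2NEt, CH2Cl2, 0 °C to rt
Reagents that add atoms: chloromethyl methyl ether (COCCl)
Why: Routine MOM protection of a phenol.

Step 17
Reactants: 28 1-bromo-4-(methoxymethoxy)benzene; 26 {2',4'-bis(methoxymethoxy)-4-[(methoxymethoxy)methyl]-3-{[4-(methoxymethoxy)phenyl]ethynyl}biphenyl-2-yl}[4-(methoxymethoxy)phenyl]methanone
Product: 30 {2',4'-bis(methoxymethoxy)-4-[(methoxymethoxy)methyl]-3-{[4-(methoxymethoxy)phenyl]ethynyl}biphenyl-2-yl}bis[4-(methoxymethoxy)phenyl]methanol, via aryllithium 29 (not isolated)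
Conditions: 28 (3 equiv), n-BuLi, THF, −78 °C; then 26, −78 to 0 °C; aq. NH4Cl
Reagents that add atoms: none
Why: 1,2-Addition of an aryllithium to a non-enolisable diaryl ketone; no deprotonation can compete, the slim alkynyl group is one of the two ortho substituents, and excess reagent compensates for the steric shielding; C7 carries two identical aryl groups, so no stereocentre arises.

Step 18
Reactants: 30 {2',4'-bis(methoxymethoxy)-4-[(methoxymethoxy)methyl]-3-{[4-(methoxymethoxy)phenyl]ethynyl}biphenyl-2-yl}bis[4-(methoxymethoxy)phenyl]methanol
Product: 31 selaginellin F, 4-{[2',4'-dihydroxy-4-(hydroxymethyl)-3-[(4-hydroxyphenyl)ethynyl]biphenyl-2-yl](4-hydroxyphenyl)methylidene}cyclohexa-2,5-dien-1-one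
Conditions: HCl (2 M), MeOH/THF, 40 °C; then NaHCO3 to pH 6
Reagents that add atoms: none
Why: Acid-catalysed acetal exchange with methanol removes all six MOM groups, and the triaryl carbinol ionises (SN1) to a cation stabilised by two 4-hydroxyphenyl rings, which on neutralisation loses a phenolic proton to give the quinone methide (fuchsone formation).

## Compound list

1 | 2-bromoresorcinol | Oc1cccc(O)c1Br | starting material
2 | 3-bromo-2,4-dihydroxybenzaldehyde | O=Cc1ccc(O)c(Br)c1O | intermediate
3 | 4-(allyloxy)-3-bromo-2-hydroxybenzaldehyde | C=CCOc1ccc(C=O)c(O)c1Br | intermediate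
4 | 3-(allyloxy)-2-bromo-6-(hydroxymethyl)phenol | C=CCOc1ccc(CO)c(O)c1Br | intermediate
5 | [3-(allyloxy)-2-bromo-6-{[(trimethylsilyl)oxy]methyl}phenoxy]trimethylsilane | C=CCOc1ccc(CO[Si](C)(C)C)c(O[Si](C)(C)C)c1Br | intermediate
6 | lithium 3-(allyloxy)-2-(trimethylsilyl)-6-{[(trimethylsilyl)oxy]methyl}phenolate | C=CCOc1ccc(CO[Si](C)(C)C)c([O-])c1[Si](C)(C)C.[Li+] | intermediate
7 | 3-(allyloxy)-2-(trimethylsilyl)-6-{[(trimethylsilyl)oxy]methyl}phenyl trifluoromethanesulfonate | C=CCOc1ccc(CO[Si](C)(C)C)c(OS(=O)(=O)C(F)(F)F)c1[Si](C)(C)C | intermediate
8 | 3-(allyloxy)-6-(hydroxymethyl)-2-(trimethylsilyl)phenyl trifluoromethanesulfonate | C=CCOc1ccc(CO)c(OS(=O)(=O)C(F)(F)F)c1[Si](C)(C)C | intermediate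
9 | 3-(allyloxy)-6-[(methoxymethoxy)methyl]-2-(trimethylsilyl)phenyl trifluoromethanesulfonate | C=CCOc1ccc(COCOC)c(OS(=O)(=O)C(F)(F)F)c1[Si](C)(C)C | intermediate
10 | 4'-hydroxyacetophenone | CC(=O)c1ccc(O)cc1 | starting material
11 | 1-[4-(methoxymethoxy)phenyl]ethan-1-one | CC(=O)c1ccc(OCOC)cc1 | intermediate
12 | methyl 4-hydroxybenzoate | COC(=O)c1ccc(O)cc1 | starting material
13 | methyl 4-(methoxymethoxy)benzoate | COC(=O)c1ccc(OCOC)cc1 | intermediate
14 | 1,3-bis[4-(methoxymethoxy)phenyl]propane-1,3-dione | COCOc1ccc(C(=O)CC(=O)c2ccc(OCOC)cc2)cc1 | intermediate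
15 | 3-(allyloxy)-6-[(methoxymethoxy)methyl]benzyne (1,2-didehydrobenzene; aryne between C1 and C6 of ring A) | C=CCOC1=CC=C(COCOC)C#C1 | intermediate
16 | cesium 5-(allyloxy)-8-[4-(methoxymethoxy)benzoyl]-7-[4-(methoxymethoxy)phenyl]-2-[(methoxymethoxy)methyl]bicyclo[4.2.0]octa-1,3,5-trien-7-olate (racemic, mixture of diastereomers) | C=CCOc1ccc(COCOC)c2c1C([O-])(c1ccc(OCOC)cc1)C2C(=O)c1ccc(OCOC)cc1.[Cs+] | intermediate
17 | 2-{3-(allyloxy)-2-[4-(methoxymethoxy)benzoyl]-6-[(methoxymethoxy)methyl]phenyl}-1-[4-(methoxymethoxy)phenyl]ethan-1-one | C=CCOc1ccc(COCOC)c(CC(=O)c2ccc(OCOC)cc2)c1C(=O)c1ccc(OCOC)cc1 | intermediate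
18 | (Z)-2-{3-(allyloxy)-2-[4-(methoxymethoxy)benzoyl]-6-[(methoxymethoxy)methyl]phenyl}-1-[4-(methoxymethoxy)phenyl]ethenyl trifluoromethanesulfonate | C=CCOc1ccc(COCOC)c(/C=C(\OS(=O)(=O)C(F)(F)F)c2ccc(OCOC)cc2)c1C(=O)c1ccc(OCOC)cc1 | intermediate
19 | [6-(allyloxy)-3-[(methoxymethoxy)methyl]-2-{[4-(methoxymethoxy)phenyl]ethynyl}phenyl][4-(methoxymethoxy)phenyl]methanone | C=CCOc1ccc(COCOC)c(C#Cc2ccc(OCOC)cc2)c1C(=O)c1ccc(OCOC)cc1 | intermediate
20 | [6-hydroxy-3-[(methoxymethoxy)methyl]-2-{[4-(methoxymethoxy)phenyl]ethynyl}phenyl][4-(methoxymethoxy)phenyl]methanone | Oc1ccc(COCOC)c(C#Cc2ccc(OCOC)cc2)c1C(=O)c1ccc(OCOC)cc1 | intermediate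
21 | 2-[4-(methoxymethoxy)benzoyl]-4-[(methoxymethoxy)methyl]-3-{[4-(methoxymethoxy)phenyl]ethynyl}phenyl trifluoromethanesulfonate | O=S(=O)(Oc1ccc(COCOC)c(C#Cc2ccc(OCOC)cc2)c1C(=O)c1ccc(OCOC)cc1)C(F)(F)F | intermediate
22 | 4-bromoresorcinol | Oc1ccc(Br)c(O)c1 | starting material
23 | 1-bromo-2,4-bis(methoxymethoxy)benzene | COCOc1ccc(Br)c(OCOC)c1 | intermediate
24 | [2,4-bis(methoxymethoxy)phenyl]lithium | [Li]c1ccc(OCOC)cc1OCOC | intermediate
25 | [2,4-bis(methoxymethoxy)phenyl]boronic acid | COCOc1ccc(B(O)O)c(OCOC)c1 | intermediate
26 | {2',4'-bis(methoxymethoxy)-4-[(methoxymethoxy)methyl]-3-{[4-(methoxymethoxy)phenyl]ethynyl}biphenyl-2-yl}[4-(methoxymethoxy)phenyl]methanone | COCOCc1ccc(-c2ccc(OCOC)cc2OCOC)c(C(=O)c2ccc(OCOC)cc2)c1C#Cc1ccc(OCOC)cc1 | intermediate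
27 | 4-bromophenol | Oc1ccc(Br)cc1 | starting material
28 | 1-bromo-4-(methoxymethoxy)benzene | COCOc1ccc(Br)cc1 | intermediate
29 | [4-(methoxymethoxy)phenyl]lithium | [Li]c1ccc(OCOC)cc1 | intermediate
30 | {2',4'-bis(methoxymethoxy)-4-[(methoxymethoxy)methyl]-3-{[4-(methoxymethoxy)phenyl]ethynyl}biphenyl-2-yl}bis[4-(methoxymethoxy)phenyl]methanol | COCOCc1ccc(-c2ccc(OCOC)cc2OCOC)c(C(O)(c2ccc(OCOC)cc2)c2ccc(OCOC)cc2)c1C#Cc1ccc(OCOC)cc1 | intermediate
31 | selaginellin F, 4-{[2',4'-dihydroxy-4-(hydroxymethyl)-3-[(4-hydroxyphenyl)ethynyl]biphenyl-2-yl](4-hydroxyphenyl)methylidene}cyclohexa-2,5-dien-1-one | O=C1C=CC(=C(c2ccc(O)cc2)c2c(-c3ccc(O)cc3O)ccc(CO)c2C#Cc2ccc(O)cc2)C=C1 | target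

## Step count and least certain steps

Total: 18 steps. Longest linear sequence: 12 steps (steps 1, 2, 3, 4, 5, 9, 10, 11, 12, 15, 17, 18).

**Step 9 (key step).**
- Risk: the aryne may be diverted into unproductive channels, namely attack at C1, O-arylation, or quenching by fluoride or solvent. The cause is that the bulky, strongly delocalised diaroylmethanide must bond at C6 directly beside the CH2OMOM group, so the favourable electronic bias of the allyloxy group is partly offset by sterics.
- Fallback: it sets out from 9 and 11 and returns at 17. Ketone 11 is acylated with dimethyl carbonate (NaH, THF, reflux) to methyl 3-[4-(methoxymethoxy)phenyl]-3-oxopropanoate F1, a smaller and more nucleophilic enolate precursor of the class for which this insertion is best established. F1 and 9 under the same CsF conditions should give methyl 2-{3-(allyloxy)-2-[4-(methoxymethoxy)benzoyl]-6-[(methoxymethoxy)methyl]phenyl}acetate F2. The ester enolate of F2 (LiN(SiMe3)2, THF, −78 °C to rt) is acylated by ester 13 in a crossed Claisen condensation to racemic methyl 2-{3-(allyloxy)-2-[4-(methoxymethoxy)benzoyl]-6-[(methoxymethoxy)methyl]phenyl}-3-[4-(methoxymethoxy)phenyl]-3-oxopropanoate F3. Krapcho dealkoxycarbonylation (LiCl, wet DMSO, 120 °C) then gives 17.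

**Step 4.**
- Risk: the sulfonylating agent may be consumed at the benzylic silyl ether oxygen, or the labile CH2O–Si group may be lost before triflation, so that the benzylic oxygen is triflated instead of, or as well as, the crowded phenolate.
- Fallback: it sets out from 4 and returns at 9, bypassing 8 and step 5. The dianion of 4 (NaH, 2.1 equiv, THF, 0 °C) is treated with one equivalent of MOMCl, which should react at the more basic alkoxide, to give 3-(allyloxy)-2-bromo-6-[(methoxymethoxy)methyl]phenol F4. Silylation with (Me3Si)2NH gives [3-(allyloxy)-2-bromo-6-[(methoxymethoxy)methyl]phenoxy]trimethylsilane F5. n-BuLi at −78 °C induces exchange and retro-Brook shift to lithium 3-(allyloxy)-6-[(methoxymethoxy)methyl]-2-(trimethylsilyl)phenolate F6, and Tf2O converts F6 directly into 9.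

**Step 10.**
- Risk: the enolate oxygen may add reversibly to the neighbouring C1 ketone (six-membered ring closure towards isochromene or benzopyrylium products), or the base may attack sulfur of the enol triflate and return the ketone instead of eliminating.
- Fallback: it sets out from 17 and returns at 19, and replaces the one-flask sulfonate route by a two-stage phosphate route with a leaving group whose P–O bond is not cleaved by amide bases. The potassium enolate of 17 (KN(SiMe3)2, THF, −78 °C) is trapped with ClP(O)(OEt)2, a hard, oxygen-selective electrophile, to give (Z)-2-{3-(allyloxy)-2-[4-(methoxymethoxy)benzoyl]-6-[(methoxymethoxy)methyl]phenyl}-1-[4-(methoxymethoxy)phenyl]ethenyl diethyl phosphate F7, which is isolated. Elimination with lithium 2,2,6,6-tetramethylpiperidide (THF, −78 to 0 °C), a base that cannot reduce the diaryl ketone by hydride transfer, then gives 19.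

**Step 15.**
- Risk: protodeboronation of the electron-rich, ortho-alkoxy boronic acid 25 may outpace transmetalation at the crowded palladium centre, accompanied by slow hydrolysis of the triflate.
- Fallback: it sets out from 21 and 23 and returns at 26, changing to an anhydrous Negishi coupling. Bromide 23 is lithiated to 24 (n-BuLi, THF, −78 °C) and transmetalated with ZnCl2 to [2,4-bis(methoxymethoxy)phenyl]zinc chloride F8, which is coupled with 21 (Pd(OAc)2, SPhos, THF, 50 °C). Arylzinc halides do not add to the diaryl ketone or the alkyne.

**Step 18.**
- Risk: the acid exposure needed to cleave the aliphatic (benzylic) acetal is longer than the phenolic acetals require. During this time water or the freed C5 hydroxymethyl group may add across the protonated alkyne, released formaldehyde equivalents may alkylate the free resorcinol, and the 2'-hydroxyl may close reversibly onto the C7 cation.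
- Fallback: it sets out from 30 and returns at 31 in two stages, so that the benzylic hydroxyl is unveiled last and cold. Brief treatment with dilute HCl in MeOH at rt removes only the five aryl acetals and dehydrates the carbinol to 4-{[2',4'-dihydroxy-3-[(4-hydroxyphenyl)ethynyl]-4-[(methoxymethoxy)methyl]biphenyl-2-yl](4-hydroxyphenyl)methylidene}cyclohexa-2,5-dien-1-one F9, which is isolated. The remaining acetal is then cleaved with Me3SiBr (CH2Cl2, −30 °C) followed by aqueous NaHCO3 to give 31.

## Further compounds

F1 | step 9 | methyl 3-[4-(methoxymethoxy)phenyl]-3-oxopropanoate | COC(=O)CC(=O)c1ccc(OCOC)cc1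
F2 | step 9 | methyl 2-{3-(allyloxy)-2-[4-(methoxymethoxy)benzoyl]-6-[(methoxymethoxy)methyl]phenyl}acetate | C=CCOc1ccc(COCOC)c(CC(=O)OC)c1C(=O)c1ccc(OCOC)cc1
F3 | step 9 | methyl 2-{3-(allyloxy)-2-[4-(methoxymethoxy)benzoyl]-6-[(methoxymethoxy)methyl]phenyl}-3-[4-(methoxymethoxy)phenyl]-3-oxopropanoate (racemic) | C=CCOc1ccc(COCOC)c(C(C(=O)OC)C(=O)c2ccc(OCOC)cc2)c1C(=O)c1ccc(OCOC)cc1
F4 | step 4 | 3-(allyloxy)-2-bromo-6-[(methoxymethoxy)methyl]phenol | C=CCOc1ccc(COCOC)c(O)c1Br
F5 | step 4 | [3-(allyloxy)-2-bromo-6-[(methoxymethoxy)methyl]phenoxy]trimethylsilane | C=CCOc1ccc(COCOC)c(O[Si](C)(C)C)c1Br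
F6 | step 4 | lithium 3-(allyloxy)-6-[(methoxymethoxy)methyl]-2-(trimethylsilyl)phenolate | C=CCOc1ccc(COCOC)c([O-])c1[Si](C)(C)C.[Li+]
F7 | step 10 | (Z)-2-{3-(allyloxy)-2-[4-(methoxymethoxy)benzoyl]-6-[(methoxymethoxy)methyl]phenyl}-1-[4-(methoxymethoxy)phenyl]ethenyl diethyl phosphate | C=CCOc1ccc(COCOC)c(/C=C(\OP(=O)(OCC)OCC)c2ccc(OCOC)cc2)c1C(=O)c1ccc(OCOC)cc1
F8 | step 15 | [2,4-bis(methoxymethoxy)phenyl]zinc chloride | COCOc1ccc([Zn]Cl)c(OCOC)c1
F9 | step 18 | 4-{[2',4'-dihydroxy-3-[(4-hydroxyphenyl)ethynyl]-4-[(methoxymethoxy)methyl]biphenyl-2-yl](4-hydroxyphenyl)methylidene}cyclohexa-2,5-dien-1-one | COCOCc1ccc(-c2ccc(O)cc2O)c(C(c2ccc(O)cc2)=C2C=CC(=O)C=C2)c1C#Cc1ccc(O)cc1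
A1 | alternative 1 | 7-bromo-3-(pivaloyloxy)-8-(pivaloyloxymethyl)-6H-benzo[c]chromen-6-one | CC(C)(C)C(=O)OCc1ccc2c(c1Br)C(=O)Oc1cc(OC(=O)C(C)(C)C)ccc1-2
A2 | alternative 1 | 3-bromo-4'-(pivaloyloxy)-4-(pivaloyloxymethyl)biphenyl-2-carboxylic acid | CC(C)(C)C(=O)OCc1ccc(-c2ccc(OC(=O)C(C)(C)C)cc2)c(C(=O)O)c1Br
A3 | alternative 2 | ring A bis-lactone (benzo[c]chromen-6-one fused with a phthalide, 3-methoxymethoxy substituted) | COCOc1ccc2c(c1)OC(=O)c1c-2ccc2c1C(=O)OC2
A4 | alternative 2 | 2-ethynyl-5-(methoxymethoxy)phenyl prop-2-yn-1-yl but-2-ynedioate | C#CCOC(=O)C#CC(=O)Oc1cc(OCOC)ccc1C#C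
A5 | alternative 3 | dimethyl 4-[2,4-bis(methoxymethoxy)phenyl]-2-hydroxy-4,5-dihydroisophthalate (racemic) | COC(=O)C1=C(O)C(C(=O)OC)=CCC1c1ccc(OCOC)cc1OCOC
A6 | alternative 3 | (E)-3-[2,4-bis(methoxymethoxy)phenyl]prop-2-enal | COCOc1ccc(/C=C/C=O)c(OCOC)c1
A7 | alternative 3 | dimethyl 3-oxopentanedioate | COC(=O)CC(=O)CC(=O)OC
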